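| flask | starting material | partner | remark | time |
|---|---|---|---|---|
| gamma | 0.56 M | 0.48 M | run made earlier |  |
| delta | 0.88 M | 0.48 M | run made earlier |  |
| theta | 0.40 M | 0.24 M | run made earlier |  |
| Wednesday's | 0.40 M | 0.480 M |  | 10 min |
| Tuesday's | 0.40 M | 0.480 M |  | 20 min |

| run | time / min | starting material / % | target / % | open intermediate / % | isomer of the product / % |
|---|---|---|---|---|---|
| gamma | 0.417 | 74 | 0 | 26 | 0 |
| gamma | 1.33 | 39 | 2 | 56 | 0 |
| gamma | 2.00 | 30 | 1 | 67 | 1 |
| gamma | 3.00 | 16 | 8 | 75 | 2 |
| gamma | 5.00 | 8 | 16 | 74 | 1 |
| gamma | 6.00 | 6 | 16 | 74 | 3 |
| delta | 0.500 | 73 | 1 | 26 | 2 |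
| delta | 0.833 | 59 | 1 | 41 | 3 |
| delta | 1.33 | 43 | 2 | 57 | 1 |
| delta | 2.00 | 31 | 3 | 68 | 1 |
| delta | 4.00 | 10 | 8 | 79 | 3 |
| delta | 6.00 | 7 | 18 | 74 | 3 |
| theta | 0.500 | 72 | 0 | 27 | 2 |
| theta | 1.50 | 40 | 1 | 58 | 0 |
| theta | 3.00 | 17 | 3 | 77 | 0 |
| theta | 4.00 | 11 | 8 | 83 | 1 |
| theta | 6.00 | 6 | 10 | 81 | 3 |

(scatter of a reading: 1.5 percentage points)

* which of these there is most of at the end, counted by the starting material in it, Wednesday's (starting material / isomer of the product / open intermediate / target)
* which of these there is most of at the end, counted by the starting material in it, Tuesday's (starting material / isomer of the product / open intermediate / target)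
* amount of the one of these that there is most of at the end, in percent of the starting material charged, Wednesday's
* amount of the one of these that there is most of at the end, in percent of the starting material charged, Tuesday's

- a reading or a percentage of target counts all its forms, free or not

- The time of reading is what separates Wednesday's flask from Tuesday's, 10 min against 20 min on the same charge, so I need one curve read twice.
- By hand I expect the amount of starting material to matter little. Gamma and delta, at [starting material] 0.56 M and 0.88 M, read 16% and 18% target at 6.00 min, a gap of 2 percentage points against a scatter of 1.5 points, so I carry their mean, 17.0%, to [starting material] 0.40 M.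
- Theta, at [partner] 0.24 M and [starting material] 0.40 M, reads 10% target at that time, less than gamma. Two settings differ there, but I have just set starting material aside, so I read the gap as partner's. But both new flasks hold [partner] 0.480 M, as gamma and delta do, so I need no correction for it.
- Gamma's last four readings add up to 99.0%, so I take them as the whole charge. Its readings of starting material and isomer of the product, 6% and 3%, leave 91.0% for target and open intermediate, the resting state of these late readings. So target passes open intermediate at a bar of 45.5%, half of that.
- Target rises by 0.0383 min⁻¹ of the charge, the mean of the late slopes in gamma and delta. From the mean at 6.00 min, that pace reaches the bar at the tie time, the moment target overtakes open intermediate: 13.4 min.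
- My reckoning puts Wednesday's 10 min before the tie time, so I expect target at 32.3% and open intermediate in front at 58.7%.
- Tuesday's 20 min falls after the tie time, so I expect target in front. The straight line gives 70.7%, which I distrust so far from the readings, and I commit to its midpoint with the bar, 58.1%.
- The forecast says open intermediate at 63% for Wednesday's and open intermediate at 46% for Tuesday's, adding “Tuesday's is nearly a tie”. It parts from my reckoning on Tuesday's flask.

- Wednesday's flask gives open intermediate at 52.0%, and Tuesday's gives target at 50.3%.

    starting material ⇌ open intermediate (K = 13.0, k = 0.0110 s⁻¹)
    partner → second intermediate (k = 0.00280 s⁻¹)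
    target ⇌ isomer of the product (K = 0.630, k = 0.00110 s⁻¹)
    open intermediate + second intermediate → target (k = 0.00640 M⁻¹ s⁻¹)
    crystals ⇌ target, rate k5*(cs5 - [target]) while solid is left; crystals form when [target] > cs5 (solubility = 0.280 M, k = 0.130 s⁻¹)

- On this charge, open intermediate and target stand level at 12.9 min. My tie time of 13.4 min still sorts the two flasks: Wednesday's reading falls before it and Tuesday's after it. The neighbouring flask on the same charge, read at 25 min, also lies later than the tie time, and there target stands in front at 52.9%, with open intermediate at 19.3%.

Readings and results are calculated with made-up constants; the scatter is artificial.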